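**Plan**
- Retrosynthesis: the quinone goes back to a bis-benzyl hydroquinone, then the O1–C2 bond of the chroman is cut, then O1 is excised from the C8a–O1 bond (C2 at the lactone level), and last the C3–aryl bond is cut.
- Enabling feature: without O1 the pyran ring contracts to the five-membered ring of a 2-aryl-5,6-dimethoxy-1-indanone (indanone C7a, C1, C2, C3 = chroman C8a, C2, C3, C4). There C3 is the α-carbon of an aryl ketone and epimerises freely, and C8a, para to the C6 methoxy group, is the carbon predisposed to migrate to oxygen.
- Forward order: B-ring bromide, then α-arylation of the indanone (C3–aryl bond), then oxygen insertion expanding the five-membered ring to the six-membered lactone, then reduction and O1–C2 closure to the chroman, then debenzylation and oxidation to the quinone.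
- Stereochemistry: the single stereocenter, C3 (S), is set by catalyst-controlled dynamic kinetic resolution in the Baeyer–Villiger step and is not touched afterwards.

Key step: step 5

Remark: compounds 1, 3 and 6 are taken as purchasable; L* in step 5 is the known C2-symmetric N,N'-dioxide bis(2,6-diisopropylanilide) built from pipecolic acid on a propane-1,3-diyl linker, used as a catalyst component, and whichever antipode makes the (S)-ketone the fast-reacting enantiomer is the one employed.

**Route**

Step 1
Reactants: 1 2,3-dimethoxy-1,4-benzoquinone
Product: 2 2,3-dimethoxybenzene-1,4-diol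
Conditions: Na2S2O4, H2O/EtOAc, rt
Reagents that add atoms: none
Why: Dithionite reduction of a quinone to its hydroquinone is fast in a two-phase medium, which also keeps the air-sensitive product away from base.

Step 2
Reactants: 2 2,3-dimethoxybenzene-1,4-diol; 3 benzyl bromide
Product: 4 1,4-bis(benzyloxy)-2,3-dimethoxybenzene
Conditions: BnBr (2.2 equiv), K2CO3, DMF, 50 °C, N2
Reagents that add atoms: benzyl bromide (compound 3), BrCc1ccccc1
Why: Williamson ether synthesis on both phenoxides; benzyl is chosen because it should survive base, palladium, peracid, hydride and Mitsunobu conditions and leaves last under neutral hydrogenolysis.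

Step 3
Reactants: 4 1,4-bis(benzyloxy)-2,3-dimethoxybenzene
Product: 5 1,4-bis(benzyloxy)-5-bromo-2,3-dimethoxybenzene
Conditions: NBS (1.0 equiv), MeCN, 0 °C to rt, dark
Reagents that add atoms: N-bromosuccinimide, O=C1CCC(=O)N1Br
Why: Electrophilic aromatic bromination of a tetra-alkoxybenzene whose two free positions are equivalent by symmetry, so only one monobromide can form and the first bromine slows a second substitution.

Step 4
Reactants: 5 1,4-bis(benzyloxy)-5-bromo-2,3-dimethoxybenzene; 6 5,6-dimethoxy-1-indanone
Product: 7 racemic 2-[2,5-bis(benzyloxy)-3,4-dimethoxyphenyl]-5,6-dimethoxy-1-indanone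
Conditions: Pd2(dba)3 (2.5 mol%), XPhos (6 mol%), NaOtBu (2.2 equiv), toluene, 80 °C
Reagents that add atoms: none
Why: Palladium-catalysed α-arylation of a ketone enolate (Buchwald–Hartwig type), in which the more acidic product is stored as its enolate and the ortho benzyloxy group hinders a second arylation; the new stereocenter forms racemic and labile, as the next step requires.

Step 5
Reactants: 7 racemic 2-[2,5-bis(benzyloxy)-3,4-dimethoxyphenyl]-5,6-dimethoxy-1-indanone
Product: 8 (3S)-3-[2,5-bis(benzyloxy)-3,4-dimethoxyphenyl]-6,7-dimethoxychroman-2-one
Conditions: Sc(OTf)3 (10 mol%), L* (12 mol%), mCPBA (1.3 equiv, slow addition), NaHCO3 (powdered, 2 equiv), EtOAc, −20 °C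
Reagents that add atoms: meta-chloroperoxybenzoic acid (mCPBA), OOC(=O)c1cccc(Cl)c1
Why: Proposed new method: the Sc(III)-bound ketone adds the peracid to give a Criegee adduct from which the aryl carbon C7a migrates from C1 to oxygen anti to the breaking O–O bond, while the two ketone enantiomers interconvert through the enol(ate) that the Lewis-acid-bound α-aryl ketone forms with bicarbonate/m-chlorobenzoate as proton shuttle. The closest known reactions are the peracid Baeyer–Villiger oxidation of 1-indanones to 3,4-dihydrocoumarins, the kinetic resolution of racemic 2-aryl cycloalkanones by chiral Sc(III)/N,N'-dioxide–peracid oxidation, and enzymatic Baeyer–Villiger oxidations run as dynamic kinetic resolutions of α-substituted ketones in basic buffer; what is new is their union on a 2-aryl-1-indanone with aryl migration. The six-membered lactone arises not by cyclisation but by ring expansion, the 1,2-shift of C7a inserting oxygen into the C1–C7a bond of the five-membered ring (new bond C8a–O1 in chroman numbering). The stereocenter (indanone C2, lactone C3) is not a migrating atom and keeps its configuration; which configuration reaches the product is decided by the chiral Sc complex, which is to oxidise the (S)-ketone faster than the (R)-ketone, and slow addition of the peracid keeps oxidation slower than racemisation. The step needs migration of the aryl carbon in preference to C2: the 5-methoxy group para to C7a lies in the ring plane and donates fully, whereas the para methoxy group of the B ring is flanked by two alkoxy groups, is twisted out of conjugation and gives C2 little help. It also needs the product to hold its configuration, which the lower C–H acidity and weaker Lewis basicity of the aryl lactone compared with the ketone should secure at −20 °C; the lactone is nonetheless reduced without delay.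

Step 6
Reactants: 8 (3S)-3-[2,5-bis(benzyloxy)-3,4-dimethoxyphenyl]-6,7-dimethoxychroman-2-one
Product: 9 (2S)-2-[2,5-bis(benzyloxy)-3,4-dimethoxyphenyl]-3-(2-hydroxy-4,5-dimethoxyphenyl)propan-1-ol
Conditions: LiBH4, THF, 0 °C
Reagents that add atoms: none
Why: Hydride reduction of an activated aryl ester (lactone) runs quickly through the aldehyde to the primary alcohol, which removes the acidity at the stereocenter, and benzyl ethers are inert.

Step 7
Reactants: 9 (2S)-2-[2,5-bis(benzyloxy)-3,4-dimethoxyphenyl]-3-(2-hydroxy-4,5-dimethoxyphenyl)propan-1-ol
Product: 10 (3S)-3-[2,5-bis(benzyloxy)-3,4-dimethoxyphenyl]-6,7-dimethoxychroman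
Conditions: PPh3, DIAD, THF, 0 °C to rt
Reagents that add atoms: none
Why: Intramolecular Mitsunobu etherification, in which the only free phenol displaces the activated primary alcohol in a 6-exo-tet closure to the chroman; the stereocenter is one carbon away from the reacting centre and is untouched.

Step 8
Reactants: 10 (3S)-3-[2,5-bis(benzyloxy)-3,4-dimethoxyphenyl]-6,7-dimethoxychroman
Product: 12 5-[(3S)-6,7-dimethoxychroman-3-yl]-2,3-dimethoxy-1,4-benzoquinone, via hydroquinone 11 (not isolated)
Conditions: H2 (1 atm), 10% Pd/C, EtOAc, rt; filter; then Ag2O, Na2SO4, rt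
Reagents that add atoms: none
Why: Hydrogenolysis of the two aryl benzyl ethers followed by silver(I) oxide oxidation of the 2,3-dimethoxyhydroquinone to the quinone, neither of which should affect the chroman ether, the veratrole ring or the C3 stereocenter.

**Compound list**

1 | 2,3-dimethoxy-1,4-benzoquinone | COC1=C(OC)C(=O)C=CC1=O | starting material
2 | 2,3-dimethoxybenzene-1,4-diol | COc1c(O)ccc(O)c1OC | intermediate
3 | benzyl bromide | BrCc1ccccc1 | starting material
4 | 1,4-bis(benzyloxy)-2,3-dimethoxybenzene | COc1c(OCc2ccccc2)ccc(OCc2ccccc2)c1OC | intermediate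
5 | 1,4-bis(benzyloxy)-5-bromo-2,3-dimethoxybenzene | COc1c(OCc2ccccc2)cc(Br)c(OCc2ccccc2)c1OC | intermediate
6 | 5,6-dimethoxy-1-indanone | COc1cc2c(cc1OC)C(=O)CC2 | starting material
7 | racemic 2-[2,5-bis(benzyloxy)-3,4-dimethoxyphenyl]-5,6-dimethoxy-1-indanone | COc1cc2c(cc1OC)C(=O)C(C2)c1cc(OCc3ccccc3)c(OC)c(OC)c1OCc1ccccc1 | intermediate
8 | (3S)-3-[2,5-bis(benzyloxy)-3,4-dimethoxyphenyl]-6,7-dimethoxychroman-2-one | COc1c(OCc2ccccc2)cc([C@H]2C(=O)Oc3cc(OC)c(OC)cc3C2)c(OCc2ccccc2)c1OC | intermediate
9 | (2S)-2-[2,5-bis(benzyloxy)-3,4-dimethoxyphenyl]-3-(2-hydroxy-4,5-dimethoxyphenyl)propan-1-ol | COc1c(OCc2ccccc2)cc([C@@H](CO)Cc2cc(OC)c(OC)cc2O)c(OCc2ccccc2)c1OC | intermediate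
10 | (3S)-3-[2,5-bis(benzyloxy)-3,4-dimethoxyphenyl]-6,7-dimethoxychroman | COc1c(OCc2ccccc2)cc([C@H]2COc3cc(OC)c(OC)cc3C2)c(OCc2ccccc2)c1OC | intermediate
11 | 5-[(3S)-6,7-dimethoxychroman-3-yl]-2,3-dimethoxybenzene-1,4-diol | COc1c(O)cc([C@H]2COc3cc(OC)c(OC)cc3C2)c(O)c1OC | intermediate
12 | 5-[(3S)-6,7-dimethoxychroman-3-yl]-2,3-dimethoxy-1,4-benzoquinone | COC1=C(OC)C(=O)C([C@H]2COc3cc(OC)c(OC)cc3C2)=CC1=O | target

**Step count**

Total step count: 8.
Longest linear sequence: 8 steps (1 to 12); 6 enters at step 4 as a purchased compound.

**Steps most likely to fail**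

1. Step 5 (proposed new method). The chiral complex may discriminate the two ketone enantiomers too weakly, or racemisation may fall behind oxidation under the peracid, so that the lactone forms with low enantiomeric purity. The fallback uses known chemistry, sets out from 7 and returns at 9. Buffered mCPBA oxidation without the chiral catalyst (NaHCO3, CH2Cl2, rt), the ordinary peracid Baeyer–Villiger oxidation of an alkoxy-substituted 1-indanone, should give racemic 3-[2,5-bis(benzyloxy)-3,4-dimethoxyphenyl]-6,7-dimethoxychroman-2-one F1. LiBH4 reduction as in step 6 then gives the racemic diol F2. Its enantiomers are separated by preparative chromatography on a polysaccharide chiral stationary phase, and the (S)-enantiomer is 9, from which step 7 continues. The price is half of the material. The fallback does not cover migration of C2 in place of the aryl carbon; the racemic run would, however, reveal which ring carbon migrates.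

2. Step 4. Oxidative addition and reductive elimination at the electron-rich bromide next to an ortho benzyloxy group may be slow, so that base-induced self-condensation of the indanone and reduction of the bromide take over. The fallback reverses the polarity of the coupling, sets out from 6 and 5 and returns at 7. Compound 6 is brominated at C2 with CuBr2 (EtOAc/CHCl3, reflux) to racemic 2-bromo-5,6-dimethoxy-1-indanone F3. Compound 5 undergoes bromine–lithium exchange (n-BuLi, THF, −78 °C) to the aryllithium F4, which ZnCl2 converts into the arylzinc chloride F5. Nickel-catalysed Negishi coupling of the secondary α-bromo ketone with the arylzinc (NiCl2·glyme, bipyridine-type ligand, glyme/THF, −30 °C to rt) should then give 7. An achiral ligand suffices because 7 is wanted racemic.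

3. Step 6. Hydride or liberated phenoxide may enolise the α-aryl aryl ester, or the transient α-aryl aldehyde, before reduction is complete, which would erode the enantiomeric purity. The fallback sets out from 8 and returns at 9. Acid-catalysed ring-opening methanolysis (HCl generated from AcCl in MeOH, rt), under which the ester should not enolise, gives the methyl ester F6, a much weaker carbon acid than the aryl lactone. Reduction of this alkyl ester with LiAlH4 (THF, −20 to 0 °C), a reaction type routinely run on α-aryl esters without loss of configuration, should then give 9.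

**Further compounds**

F1 | step 5 | racemic 3-[2,5-bis(benzyloxy)-3,4-dimethoxyphenyl]-6,7-dimethoxychroman-2-one | COc1c(OCc2ccccc2)cc(C2C(=O)Oc3cc(OC)c(OC)cc3C2)c(OCc2ccccc2)c1OC
F2 | step 5 | racemic 2-[2,5-bis(benzyloxy)-3,4-dimethoxyphenyl]-3-(2-hydroxy-4,5-dimethoxyphenyl)propan-1-ol | COc1c(OCc2ccccc2)cc(C(CO)Cc2cc(OC)c(OC)cc2O)c(OCc2ccccc2)c1OC
F3 | step 4 | racemic 2-bromo-5,6-dimethoxy-1-indanone | COc1cc2c(cc1OC)C(=O)C(Br)C2
F4 | step 4 | [2,5-bis(benzyloxy)-3,4-dimethoxyphenyl]lithium | [Li]c1cc(OCc2ccccc2)c(OC)c(OC)c1OCc1ccccc1
F5 | step 4 | [2,5-bis(benzyloxy)-3,4-dimethoxyphenyl]zinc chloride | COc1c(OCc2ccccc2)cc([Zn]Cl)c(OCc2ccccc2)c1OC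
F6 | step 6 | methyl (2S)-2-[2,5-bis(benzyloxy)-3,4-dimethoxyphenyl]-3-(2-hydroxy-4,5-dimethoxyphenyl)propanoate | COc1c(OCc2ccccc2)cc([C@@H](C(=O)OC)Cc2cc(OC)c(OC)cc2O)c(OCc2ccccc2)c1OC
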